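**Retrosynthetic overview** (locants C1–C9 are those of the bicyclo[3.3.1]nonane target and are also used for the monocyclic precursors)
1. Target 22 ⇐ O-demethylation and C3-isobutyrylation of bicyclic vinylogous ester 19 ⇐ endo-C7 prenyl by exo-face hydroboration/B-alkyl Suzuki coupling of the 7-methylidene compound 16.
2. 16 ⇐ one-carbon ring expansion of monocyclic 2-methoxycyclopent-2-ene-1,4-dione 14: the tethered diazo carbon C5 adds to C9 (closing ring C1–C8–C7–C6–C5–C9) and inserts into the C9–C4 bond, so the five-membered ring C1–C2–C3–C4–C9 becomes the six-membered ring C1–C2–C3–C4–C5–C9.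
3. Enabling feature: in 14 the ring ketone C9 lies between quaternary C1, which carries the four-atom tether C8–C7–C6–C5(=N2), and the alkenyl carbon C4 of the enol ether, while the other carbonyl C2 is a deactivated vinylogous ester.
4. 14 ⇐ trione 12 ⇐ enantioselective Claisen rearrangement of diosphenol allyl ether 11 (sets C1 and the C1–C8 bond between two quaternary carbons) ⇐ Mitsunobu union of trione 4 (6-methylhept-5-en-2-one + diethyl oxalate) with allylic alcohol 10 (from diethyl isopropylidenemalonate).
5. Ring order: five-membered trione ring (step 1), then the carbocycle through C5–C9 and the six-membered trione ring together (step 9).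

Key step: step 9

Remark: β-triketone and vinylogous-acid compounds (4, 12, 13, 22) are drawn as one enol tautomer. O-alkylation of 4 is assumed to occur at the enol oxygen drawn.

Step 1
Reactants: 1 6-methylhept-5-en-2-one; 2 diethyl oxalate (2.2 equiv)
Product: 4 2-hydroxy-3-(3-methylbut-2-en-1-yl)cyclopent-2-ene-1,4-dione, via ethoxalyl trione 3 (not isolated)
Conditions: NaOEt (3.5 equiv), EtOH, 0 °C to reflux; then 2 M NaOH, 40 °C; then 2 M HCl, 0 °C
Reagents that add atoms: none
Why: Oxalate Claisen condensation at the methyl group and Dieckmann-type closure from the other α-carbon should give the cyclopentane-1,2,4-trione (the route used for the 3-methyl analogue from butanone), and hydroxide then removes the extra ethoxalyl group by retro-Claisen cleavage without the hot acid that would cyclise the prenyl group onto the enol.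

Step 2
Reactants: 5 diethyl 2-(propan-2-ylidene)propanedioate
Product: 6 2-(propan-2-ylidene)propane-1,3-diol
Conditions: DIBAL-H (4.4 equiv), CH2Cl2, −78 to 0 °C; Rochelle salt work-up
Reagents that add atoms: none
Why: DIBAL-H should reduce both ester groups of the alkylidene malonate in the 1,2-sense to the allylic diol (ester reduction), conjugate reduction being disfavoured at the fully substituted β-carbon.

Step 3
Reactants: 6 2-(propan-2-ylidene)propane-1,3-diol
Product: 7 2-(hydroxymethyl)-3-methylbut-2-en-1-yl acetate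
Conditions: Ac2O (1.0 equiv), Et3N, DMAP (cat.), CH2Cl2, −20 °C; diol and diacetate recycled
Reagents that add atoms: acetic anhydride, CC(=O)OC(C)=O
Why: The two hydroxyl groups are equivalent, so statistical monoacylation at low temperature should give the monoacetate (acylation).

Step 4
Reactants: 7 2-(hydroxymethyl)-3-methylbut-2-en-1-yl acetate; 8 tributyl(1-ethoxyethenyl)stannane
Product: 10 4-(hydroxymethyl)-5-methylhex-4-en-2-one, via enol ether 9 (not isolated)
Conditions: Pd(PPh3)4 (5 mol %), LiCl (3 equiv), DMF, 50 °C; then 1 M HCl, THF, 0 °C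
Reagents that add atoms: water, O
Why: Pd(0) ionises the allylic acetate and the vinylstannane couples at the unhindered CH2 terminus of the π-allyl (Stille coupling of an allyl acetate), after which mild acid hydrolyses the 1-ethoxyvinyl group to the methyl ketone.

Step 5
Reactants: 4 2-hydroxy-3-(3-methylbut-2-en-1-yl)cyclopent-2-ene-1,4-dione; 10 4-(hydroxymethyl)-5-methylhex-4-en-2-one
Product: 11 3-(3-methylbut-2-en-1-yl)-2-{[3-methyl-2-(2-oxopropyl)but-2-en-1-yl]oxy}cyclopent-2-ene-1,4-dione
Conditions: PPh3, DIAD, THF, 0 °C to rt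
Reagents that add atoms: none
Why: The enol OH of 4 is a vinylogous acid and should serve as Mitsunobu pronucleophile, being O-alkylated by the primary allylic alcohol with SN2 regiochemistry (Mitsunobu etherification) to give an allyl vinyl ether with an acyl group on each vinyl carbon.

Step 6
Reactants: 11 3-(3-methylbut-2-en-1-yl)-2-{[3-methyl-2-(2-oxopropyl)but-2-en-1-yl]oxy}cyclopent-2-ene-1,4-dione
Product: 12 (5S)-2-hydroxy-5-(2-methyl-3-methylidene-5-oxohexan-2-yl)-5-(3-methylbut-2-en-1-yl)cyclopent-2-ene-1,4-dione
Conditions: [Cu(t-Bu-box)](SbF6)2 (10 mol %; ligand antipode chosen by screening to give the 5S product), 4 Å MS, CH2Cl2, 0 to 25 °C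
Reagents that add atoms: none
Why: Proposed new method: chelation of the ether oxygen and the adjacent ring carbonyl of the 2-alkoxy-enedione by a chiral Cu(II)-bis(oxazoline) Lewis acid should polarise the C–O bond and let the [3,3]-shift run at room temperature through one face of the ring, forming the C1–C8 bond between two quaternary carbons and the C1 stereocentre under catalyst control; the closest known reaction types are the Cu(II)-box-catalysed enantioselective Claisen rearrangement of 2-alkoxycarbonyl allyl vinyl ethers, the hydrogen-bond-donor-catalysed Claisen rearrangement of O-allyl β-keto esters to α-quaternary products, and the thermal Claisen rearrangement of diosphenol allyl ethers.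

Step 7
Reactants: 12 (5S)-2-hydroxy-5-(2-methyl-3-methylidene-5-oxohexan-2-yl)-5-(3-methylbut-2-en-1-yl)cyclopent-2-ene-1,4-dione
Product: 13 (5S)-2-hydroxy-5-(3-methylbut-2-en-1-yl)-5-(2-methyl-3-methylidene-5-{2-[2-(trifluoromethyl)benzenesulfonyl]hydrazinylidene}hexan-2-yl)cyclopent-2-ene-1,4-dione
Conditions: 2-(trifluoromethyl)benzenesulfonohydrazide (1.05 equiv), MeOH, rt
Reagents that add atoms: 2-(trifluoromethyl)benzenesulfonohydrazide, NNS(=O)(=O)c1ccccc1C(F)(F)F
Why: The unhindered methyl ketone should condense selectively (hydrazone formation, catalysed by the substrate's own acidity), because the ring carbonyls are either part of the enolised vinylogous acid or shielded by the quaternary carbon.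

Step 8
Reactants: 13 the N-sulfonylhydrazone of step 7
Product: 14 (5S)-2-methoxy-5-(3-methylbut-2-en-1-yl)-5-(2-methyl-3-methylidene-5-{2-[2-(trifluoromethyl)benzenesulfonyl]hydrazinylidene}hexan-2-yl)cyclopent-2-ene-1,4-dione
Conditions: TMSCHN2 (1.05 equiv), MeOH/toluene, −20 to 0 °C
Reagents that add atoms: (trimethylsilyl)diazomethane, C[Si](C)(C)C=[N+]=[N-]
Why: The diazo reagent should methylate the acidic enol much faster than the hydrazone N–H, and at the enol oxygen remote from the quaternary carbon (O-methylation of a vinylogous acid), which leaves C9 as the only carbonyl that is not deactivated.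

Step 9
Reactants: 14 the methyl enol ether of step 8
Product: 16 (1S,5R)-4-methoxy-5,8,8-trimethyl-7-methylidene-1-(3-methylbut-2-en-1-yl)bicyclo[3.3.1]non-3-ene-2,9-dione, via diazoalkane 15 (not isolated)
Conditions: NaH (1.5 equiv), CH2Cl2 (0.005 M), −20 to 30 °C
Reagents that add atoms: none
Why: Proposed new method: deprotonation of the N-sulfonylhydrazone expels sulfinate below 30 °C to give the non-stabilised diazoalkane 15, whose nucleophilic carbon C5 adds 6-exo-trig to the C9 carbonyl and closes the carbocycle C1–C8–C7–C6–C5–C9; in the resulting diazonium alkoxide the alkenyl carbon C4 shifts from C9 to C5 with loss of N2, which turns the five-membered ring C1–C2–C3–C4–C9 into the six-membered ring C1–C2–C3–C4–C5–C9 by 1,2-shift (not by cyclisation) and makes C9 the bridging ketone. The closest known reaction type is the intramolecular diazoalkane–ketone ring enlargement of 2-(ω-diazoalkyl)cycloalkanones (Tiffeneau–Demjanov-type homologation with Bamford–Stevens generation of the diazo group), which gives bridged bicyclic ketones by migration of the distal α-carbon but has not been run on an enedione with alkenyl migration. C1 keeps its configuration because none of its bonds is touched, and the new quaternary centre C5 can only form with the configuration that lets the C2–C3–C4 bridge span C1 and C5 on one face, so it is dictated by C1. The step needs attack at C9 rather than at C2 or by dipolar cycloaddition at C3=C4, which is secured by C2 being a vinylogous ester carbonyl, by the six- versus seven-membered transition state, by the donor OMe on the alkene and by high dilution. It also needs migration of C4 rather than of C1 or epoxide closure, which is secured by the high migratory aptitude of the electron-rich alkenyl carbon, by the acyl-deactivated quaternary C1, and by the chair-like betaine with equatorial methyl and axial N2 that places N2 gauche to O– and antiperiplanar to C4.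

Step 10
Reactants: 16 (1S,5R)-4-methoxy-5,8,8-trimethyl-7-methylidene-1-(3-methylbut-2-en-1-yl)bicyclo[3.3.1]non-3-ene-2,9-dione; 17 1-bromo-2-methylprop-1-ene
Product: 19 (1S,5R,7R)-4-methoxy-5,8,8-trimethyl-1,7-bis(3-methylbut-2-en-1-yl)bicyclo[3.3.1]non-3-ene-2,9-dione, via alkylborane 18 (not isolated)
Conditions: 9-BBN (1.3 equiv), THF, 0 to 25 °C; then 17, Pd(dppf)Cl2 (5 mol %), AsPh3, Cs2CO3, DMF/H2O, 50 °C
Reagents that add atoms: none
Why: 9-BBN should add to the 1,1-disubstituted exocyclic alkene in preference to the trisubstituted prenyl alkene and from the exo (equatorial) direction, because the endo trajectory is blocked by the syn-axial C1–C2 and C5–C4 bonds of the enone bridge, so H ends up exo and the CH2B group endo at C7, and B-alkyl Suzuki–Miyaura coupling with the alkenyl bromide then completes the prenyl group.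

Step 11
Reactants: 19 (1S,5R,7R)-4-methoxy-5,8,8-trimethyl-1,7-bis(3-methylbut-2-en-1-yl)bicyclo[3.3.1]non-3-ene-2,9-dione; 20 2-methylpropanoyl chloride
Product: 21 (1R,5R,7R)-4-methoxy-5,8,8-trimethyl-1,7-bis(3-methylbut-2-en-1-yl)-3-(2-methylpropanoyl)bicyclo[3.3.1]non-3-ene-2,9-dione
Conditions: LiTMP (1.5 equiv), THF, −78 °C; then 20, −78 to −40 °C
Reagents that add atoms: none
Why: With both bridgeheads quaternary, LiTMP should remove only the vinylic C3–H of the vinylogous ester, and the vinyllithium is C-acylated by the acid chloride (metalation/acylation, the usual way to place the C3 acyl group in bicyclic acylphloroglucinols); the descriptor at C1 changes by priority only.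

Step 12
Reactants: 21 (1R,5R,7R)-4-methoxy-5,8,8-trimethyl-1,7-bis(3-methylbut-2-en-1-yl)-3-(2-methylpropanoyl)bicyclo[3.3.1]non-3-ene-2,9-dione
Product: 22 (1R,5R,7R)-4-hydroxy-5,8,8-trimethyl-1,7-bis(3-methylbut-2-en-1-yl)-3-(2-methylpropanoyl)bicyclo[3.3.1]non-3-ene-2,9-dione (target)
Conditions: LiCl (5 equiv), DMSO, 120 °C; then dilute HCl, 0 °C
Reagents that add atoms: none
Why: Chloride should demethylate the vinylogous methyl ester by SN2 attack at the methyl group (Krapcho-type dealkylation), freeing the enolised β-triketone without the acid that would cyclise the prenyl groups.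

**Compound list**
1 | 6-methylhept-5-en-2-one | CC(=O)CCC=C(C)C | starting material
2 | diethyl oxalate | CCOC(=O)C(=O)OCC | starting material
3 | ethyl 2-[3-(3-methylbut-2-en-1-yl)-2,4,5-trioxocyclopentyl]-2-oxoacetate | CCOC(=O)C(=O)C1C(=O)C(CC=C(C)C)C(=O)C1=O | intermediate
4 | 2-hydroxy-3-(3-methylbut-2-en-1-yl)cyclopent-2-ene-1,4-dione | OC1=C(CC=C(C)C)C(=O)CC1=O | intermediate
5 | diethyl 2-(propan-2-ylidene)propanedioate | CCOC(=O)C(=C(C)C)C(=O)OCC | starting material
6 | 2-(propan-2-ylidene)propane-1,3-diol | CC(C)=C(CO)CO | intermediate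
7 | 2-(hydroxymethyl)-3-methylbut-2-en-1-yl acetate | CC(=O)OCC(CO)=C(C)C | intermediate
8 | tributyl(1-ethoxyethenyl)stannane | CCCC[Sn](CCCC)(CCCC)C(=C)OCC | starting material
9 | 4-ethoxy-2-(propan-2-ylidene)pent-4-en-1-ol | CCOC(=C)CC(CO)=C(C)C | intermediate
10 | 4-(hydroxymethyl)-5-methylhex-4-en-2-one | CC(=O)CC(CO)=C(C)C | intermediate
11 | 3-(3-methylbut-2-en-1-yl)-2-{[3-methyl-2-(2-oxopropyl)but-2-en-1-yl]oxy}cyclopent-2-ene-1,4-dione | CC(=O)CC(COC1=C(CC=C(C)C)C(=O)CC1=O)=C(C)C | intermediate
12 | (5S)-2-hydroxy-5-(2-methyl-3-methylidene-5-oxohexan-2-yl)-5-(3-methylbut-2-en-1-yl)cyclopent-2-ene-1,4-dione | OC1=CC(=O)[C@@](CC=C(C)C)(C1=O)C(C)(C)C(=C)CC(C)=O | intermediate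
13 | (5S)-2-hydroxy-5-(3-methylbut-2-en-1-yl)-5-(2-methyl-3-methylidene-5-{2-[2-(trifluoromethyl)benzenesulfonyl]hydrazinylidene}hexan-2-yl)cyclopent-2-ene-1,4-dione | OC1=CC(=O)[C@@](CC=C(C)C)(C1=O)C(C)(C)C(=C)CC(C)=NNS(=O)(=O)c1ccccc1C(F)(F)F | intermediate
14 | (5S)-2-methoxy-5-(3-methylbut-2-en-1-yl)-5-(2-methyl-3-methylidene-5-{2-[2-(trifluoromethyl)benzenesulfonyl]hydrazinylidene}hexan-2-yl)cyclopent-2-ene-1,4-dione | COC1=CC(=O)[C@@](CC=C(C)C)(C1=O)C(C)(C)C(=C)CC(C)=NNS(=O)(=O)c1ccccc1C(F)(F)F | intermediate
15 | (5S)-5-(5-diazo-2-methyl-3-methylidenehexan-2-yl)-2-methoxy-5-(3-methylbut-2-en-1-yl)cyclopent-2-ene-1,4-dione | COC1=CC(=O)[C@@](CC=C(C)C)(C1=O)C(C)(C)C(=C)CC(C)=[N+]=[N-] | intermediate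
16 | (1S,5R)-4-methoxy-5,8,8-trimethyl-7-methylidene-1-(3-methylbut-2-en-1-yl)bicyclo[3.3.1]non-3-ene-2,9-dione | C=C1C[C@@]2(C)C(=O)[C@](CC=C(C)C)(C(=O)C=C2OC)C1(C)C | intermediate
17 | 1-bromo-2-methylprop-1-ene | CC(C)=CBr | starting material
18 | (1S,5R,7R)-7-[(9-borabicyclo[3.3.1]nonan-9-yl)methyl]-4-methoxy-5,8,8-trimethyl-1-(3-methylbut-2-en-1-yl)bicyclo[3.3.1]non-3-ene-2,9-dione | C1CCC2CCCC1B2C[C@@H]1C[C@@]2(C)C(=O)[C@](CC=C(C)C)(C(=O)C=C2OC)C1(C)C | intermediate
19 | (1S,5R,7R)-4-methoxy-5,8,8-trimethyl-1,7-bis(3-methylbut-2-en-1-yl)bicyclo[3.3.1]non-3-ene-2,9-dione | CC(C)=CC[C@@H]1C[C@@]2(C)C(=O)[C@](CC=C(C)C)(C(=O)C=C2OC)C1(C)C | intermediate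
20 | 2-methylpropanoyl chloride | CC(C)C(Cl)=O | starting material
21 | (1R,5R,7R)-4-methoxy-5,8,8-trimethyl-1,7-bis(3-methylbut-2-en-1-yl)-3-(2-methylpropanoyl)bicyclo[3.3.1]non-3-ene-2,9-dione | CC(C)=CC[C@@H]1C[C@@]2(C)C(=O)[C@](CC=C(C)C)(C(=O)C(C(=O)C(C)C)=C2OC)C1(C)C | intermediate
22 | (1R,5R,7R)-4-hydroxy-5,8,8-trimethyl-1,7-bis(3-methylbut-2-en-1-yl)-3-(2-methylpropanoyl)bicyclo[3.3.1]non-3-ene-2,9-dione | CC(C)=CC[C@@H]1C[C@@]2(C)C(=O)[C@](CC=C(C)C)(C(=O)C(C(=O)C(C)C)=C2O)C1(C)C | target

Total step count: 12. Longest linear sequence: 11 steps (5 → 6 → 7 → 10 → 11 → 12 → 13 → 14 → 16 → 19 → 21 → 22).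

**Steps most likely to fail**

Step 9 (Proposed new method). The diazo carbon may be consumed by dipolar cycloaddition to the C3=C4 bond or by azine formation before it reaches C9. The diazonium alkoxide may also collapse by migration of C1 or by epoxide closure instead of migration of C4. The fallback uses known reactions, is still an expansion of the five-membered ring, and sets out from 12. The sodium enolate of 12 (which masks the vinylogous acid) is treated with SmI2 in THF/t-BuOH at −78 °C, so that the ketyl of the methyl ketone adds to C9 (intramolecular pinacol coupling). This should give the cis-fused diol 3,3a,4-trihydroxy-4,7,7-trimethyl-6-methylidene-7a-(3-methylbut-2-en-1-yl)-3a,4,5,6,7,7a-hexahydro-1H-inden-1-one F1. BF3·OEt2 in CH2Cl2 at −78 °C should then ionise the tertiary C5–OH, and the alkenyl carbon C4 shifts from C9 to C5 (pinacol rearrangement) to give the bicyclic trione (1S,5R)-4-hydroxy-5,8,8-trimethyl-7-methylidene-1-(3-methylbut-2-en-1-yl)bicyclo[3.3.1]non-3-ene-2,9-dione F2. O-Methylation with trimethylsilyldiazomethane returns to the route at 16.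

Step 6 (Proposed new method). Enantioinduction may be insufficient, or the Lewis acid may ionise the allyl ether and give the linear C-allyl isomer by [1,3]-shift instead of the [3,3]-shift. The fallback sets out from 11. Thermal Claisen rearrangement (toluene, 110 °C, known for diosphenol allyl ethers) should give the racemic trione 2-hydroxy-5-(2-methyl-3-methylidene-5-oxohexan-2-yl)-5-(3-methylbut-2-en-1-yl)cyclopent-2-ene-1,4-dione F3. This vinylogous acid is resolved classically with 1-phenylethylamine (used as whichever enantiomer gives the less soluble salt of the S acid). The salt 1-phenylethylammonium (5S)-enolate F4 is collected, while the diastereomeric salt 1-phenylethylammonium (5R)-enolate F5 stays in the mother liquor. Dilute HCl liberates the acid and returns to the route at 12.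

Step 10. Exo-facial selectivity in the hydroboration may be insufficient. The hindered alkene may react so slowly that 9-BBN begins to reduce the carbonyl groups, or transmetalation of the hindered endo alkylborane may be sluggish. The fallback sets out from 16. Rhodium-catalysed hydroformylation (Rh(acac)(CO)2, bulky phosphite, CO/H2, toluene, 60 °C) adds H to C7 and the formyl group to the terminal carbon from the same exo face without a boron intermediate. It should give the aldehyde 2-[(1S,5R,7S)-4-methoxy-5,8,8-trimethyl-1-(3-methylbut-2-en-1-yl)-2,9-dioxobicyclo[3.3.1]non-3-en-7-yl]acetaldehyde F6 (same spatial arrangement at C7 as in 19; the descriptor changes by priority only). Wittig reaction with isopropylidenetriphenylphosphorane (THF, −78 to 0 °C) returns to the route at 19.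

Further compounds
F1 | step 9 | 3,3a,4-trihydroxy-4,7,7-trimethyl-6-methylidene-7a-(3-methylbut-2-en-1-yl)-3a,4,5,6,7,7a-hexahydro-1H-inden-1-one (cis-3a,4-diol, C7a as C1 of 12) | OC1=CC(=O)[C@]2(CC=C(C)C)C(C)(C)C(=C)CC(C)(O)C12O
F2 | step 9 | (1S,5R)-4-hydroxy-5,8,8-trimethyl-7-methylidene-1-(3-methylbut-2-en-1-yl)bicyclo[3.3.1]non-3-ene-2,9-dione | C=C1C[C@@]2(C)C(=O)[C@](CC=C(C)C)(C(=O)C=C2O)C1(C)C
F3 | step 6 | racemic 2-hydroxy-5-(2-methyl-3-methylidene-5-oxohexan-2-yl)-5-(3-methylbut-2-en-1-yl)cyclopent-2-ene-1,4-dione | OC1=CC(=O)C(CC=C(C)C)(C1=O)C(C)(C)C(=C)CC(C)=O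
F4 | step 6 | 1-phenylethylammonium salt of (5S)-12 (amine stereochemistry not shown here or in F5) | CC([NH3+])c1ccccc1.[O-]C1=CC(=O)[C@@](CC=C(C)C)(C1=O)C(C)(C)C(=C)CC(C)=O
F5 | step 6 | 1-phenylethylammonium salt of the (5R)-enantiomer of 12 | CC([NH3+])c1ccccc1.[O-]C1=CC(=O)[C@](CC=C(C)C)(C1=O)C(C)(C)C(=C)CC(C)=O
F6 | step 10 | 2-[(1S,5R,7S)-4-methoxy-5,8,8-trimethyl-1-(3-methylbut-2-en-1-yl)-2,9-dioxobicyclo[3.3.1]non-3-en-7-yl]acetaldehyde | O=CC[C@@H]1C[C@@]2(C)C(=O)[C@](CC=C(C)C)(C(=O)C=C2OC)C1(C)C
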